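## Retrosynthetic overview
1. The target comes from its bis-TBS ether by buffered fluoride desilylation.
2. Key disconnection: C5–C6 and O1–C2 of the dihydropyranone, made in one carbene-catalysed formal [4+2] between an epoxy aldehyde and a 4-acyloxycrotonate aryl ester that already carries the dienoate chain.
3. Donor: dienoic acid plus 4-nitrophenyl 4-bromocrotonate (carboxylate SN2). The acid comes from 4-silyloxybutanal by organocatalytic α-hydroxymethylation (C6'), Wittig and HWE.
4. Aldehyde: meso-2,4-dimethylglutaric anhydride, then alkaloid-catalysed methanolysis (C7, C9), reduction, iodination, Negishi coupling, Shi epoxidation (C11, C12) and partial reduction.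
5. Ring order: the oxirane is formed first (step 10) and the dihydropyranone second (step 12).

Numbering used: lactone O1, C2–C6; side chain C7–C13; acyl chain C1'–C8'.

Assumption: for step 6 the named catalyst enantiomer (or pseudo-enantiomer) is taken to give the drawn product, and its equally available antipode would replace it without changing the route; for step 12 the two catalyst enantiomers are equally available, and the one that furnishes the drawn product is used; 1, 14 and the L-fructose-derived Shi ketone are taken as purchasable.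

## Route

Step 1
Reactants: 1 4-[(tert-butyldimethylsilyl)oxy]butanal; 2 formaldehyde (37% aqueous)
Product: 4 (2R)-4-[(tert-butyldimethylsilyl)oxy]-2-{[(tert-butyldimethylsilyl)oxy]methyl}butanal, via hydroxymethyl aldehyde 3 (not isolated)
Conditions: (S)-2-[diphenyl(trimethylsilyloxy)methyl]pyrrolidine (10 mol %), 2 (3 equiv), pH 7 buffer (KH2PO4/K2HPO4), toluene, rt; organic layer separated and dried; then TBSCl, imidazole, CH2Cl2, 0 °C to rt
Reagents that add atoms: tert-butyldimethylsilyl chloride, CC(C)(C)[Si](C)(C)Cl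
Why: Enamine-catalysed α-hydroxymethylation (organocatalytic cross-aldol with formaldehyde), in which the diphenyl(silyloxy)methyl group shields one face of the E-enamine so that formaldehyde adds to the open face and sets C6' (R in the aldehyde, S in the target), while immediate silylation stops hemiacetal formation, retro-aldol and racemisation.

Step 2
Reactants: 4 (2R)-bis-silyloxy aldehyde; 5 2-(triphenyl-λ5-phosphanylidene)propanal
Product: 6 (2E,4S)-6-[(tert-butyldimethylsilyl)oxy]-4-{[(tert-butyldimethylsilyl)oxy]methyl}-2-methylhex-2-enal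
Conditions: 5 (1.3 equiv), toluene, 90 °C
Reagents that add atoms: none
Why: Wittig olefination with a stabilised formyl ylide gives the (E)-2-methylenal, and the salt-free neutral conditions leave the α-stereocentre and both silyl ethers untouched.

Step 3
Reactants: 6 (2E,4S)-enal; 7 (diethoxyphosphoryl)acetic acid
Product: 9 (2E,4E,6S)-8-[(tert-butyldimethylsilyl)oxy]-6-{[(tert-butyldimethylsilyl)oxy]methyl}-4-methylocta-2,4-dienoic acid, via dilithio phosphonoacetate 8 (not isolated)
Conditions: 7, n-BuLi (2.05 equiv), THF, −78 to 0 °C; then 6, −78 °C to rt; 1 M aq KHSO4 work-up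
Reagents that add atoms: none
Why: Horner–Wadsworth–Emmons olefination with the phosphonoacetate dianion is E-selective on enals and delivers the free dienoic acid directly, avoiding both an ester hydrolysis and the amine/heat conditions that could racemise C6' through a dienamine.

Step 4
Reactants: 10 (2E)-4-bromobut-2-enoic acid; 11 4-nitrophenol
Product: 12 4-nitrophenyl (2E)-4-bromobut-2-enoate
Conditions: DCC, CH2Cl2, 0 °C to rt
Reagents that add atoms: none
Why: Carbodiimide esterification gives the activated aryl ester that a carbene can later be acylated by, and leaving out DMAP avoids displacement of the allylic bromide.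

Step 5
Reactants: 9 dienoic acid; 12 4-nitrophenyl (2E)-4-bromobut-2-enoate
Product: 13 4-nitrophenyl (2E)-4-{[(2E,4E,6S)-8-[(tert-butyldimethylsilyl)oxy]-6-{[(tert-butyldimethylsilyl)oxy]methyl}-4-methylocta-2,4-dienoyl]oxy}but-2-enoate
Conditions: KHCO3 (1.2 equiv), DMF, 0 °C to rt
Reagents that add atoms: none
Why: SN2 alkylation of the carboxylate at the activated allylic bromide is much faster than its thermodynamically uphill attack on the aryl ester, so the C5–O acyl bond of the target is put in place without any protecting group at that oxygen.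

Step 6
Reactants: 14 meso-2,4-dimethylglutaric anhydride [(3R,5S)-3,5-dimethyloxane-2,6-dione]
Product: 15 (2R,4S)-5-methoxy-2,4-dimethyl-5-oxopentanoic acid
Conditions: (DHQD)2AQN (20 mol %), MeOH (10 equiv), Et2O, −40 °C
Reagents that add atoms: methanol, CO
Why: Cinchona-alkaloid-catalysed (general-base) desymmetrising methanolysis of a meso anhydride delivers methanol to one enantiotopic carbonyl, which fixes the absolute configuration of C7 and C9 in one operation while their syn relationship comes from the meso ring.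

Step 7
Reactants: 15 hemiester
Product: 16 methyl (2S,4R)-5-hydroxy-2,4-dimethylpentanoate
Conditions: BH3·SMe2 (1.2 equiv), THF, −10 °C to rt; aqueous quench; used at once
Reagents that add atoms: none
Why: Chemoselective borane reduction of a carboxylic acid (through the acyloxyborane) spares the methyl ester and both stereocentres, and prompt use forestalls δ-lactonisation.

Step 8
Reactants: 16 hydroxy ester
Product: 17 methyl (2S,4R)-5-iodo-2,4-dimethylpentanoate
Conditions: I2, PPh3, imidazole, CH2Cl2, 0 °C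
Reagents that add atoms: iodine, [I][I]
Why: Appel-type iodination (Garegg–Samuelsson conditions) displaces the activated primary alcohol by SN2 at a non-stereogenic CH2 under conditions too mild to epimerise C7.

Step 9
Reactants: 17 iodo ester; 18 (2E)-2-bromobut-2-ene
Product: 20 methyl (2S,4R,6E)-2,4,6-trimethyloct-6-enoate, via alkylzinc iodide 19 (not isolated)
Conditions: Zn dust (activated with BrCH2CH2Br/Me3SiCl), LiCl, THF, 40 °C; then 18, PdCl2(dppf) (3 mol %), THF, rt to 45 °C
Reagents that add atoms: none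
Why: Negishi sp3–sp2 cross-coupling works here because zinc insertion tolerates the ester, the metal sits on a non-stereogenic primary carbon, and the alkenyl bromide couples with retention to give the E-trisubstituted alkene.

Step 10
Reactants: 20 alkenyl ester
Product: 21 methyl (2S,4R)-5-[(2S,3S)-2,3-dimethyloxiran-2-yl]-2,4-dimethylpentanoate
Conditions: 1,2:4,5-di-O-isopropylidene-β-L-erythro-2,3-hexodiulo-2,6-pyranose (ent-Shi ketone, 30 mol %), Oxone (2KHSO5·KHSO4·K2SO4), K2CO3, Bu4NHSO4 (cat.), aq Na2B4O7/Na2EDTA buffer, MeCN–CH2(OMe)2, 0 °C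
Reagents that add atoms: potassium peroxymonosulfate (active part of Oxone), [K+].[O-]S(=O)(=O)OO
Why: Shi asymmetric epoxidation (chiral dioxirane, spiro transition state) is at its best with E-trisubstituted alkenes, and because the D-fructose ketone gives R,R-epoxides for this substitution pattern, its enantiomer sets C11 and C12 as S,S under catalyst control with syn oxygen delivery.

Step 11
Reactants: 21 epoxy ester
Product: 22 (2S,4R)-5-[(2S,3S)-2,3-dimethyloxiran-2-yl]-2,4-dimethylpentanal
Conditions: i-Bu2AlH (1.1 equiv), CH2Cl2, −78 °C; MeOH, then aq potassium sodium tartrate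
Reagents that add atoms: none
Why: Partial ester reduction with i-Bu2AlH stops at the tetrahedral aluminium hemiacetal at −78 °C and releases the aldehyde only on quench, without opening the trisubstituted epoxide or epimerising C7.

Step 12
Reactants: 13 γ-acyloxycrotonate aryl ester; 22 epoxy aldehyde
Product: 23 (2R,3R)-2-{(2S,4R)-5-[(2S,3S)-2,3-dimethyloxiran-2-yl]-4-methylpentan-2-yl}-6-oxo-3,6-dihydro-2H-pyran-3-yl (2E,4E,6S)-8-[(tert-butyldimethylsilyl)oxy]-6-{[(tert-butyldimethylsilyl)oxy]methyl}-4-methylocta-2,4-dienoate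
Conditions: 5-[hydroxy(diphenyl)methyl]-2-mesityl-6,7-dihydro-5H-pyrrolo[2,1-c][1,2,4]triazol-2-ium tetrafluoroborate (15 mol %, enantiomer chosen for the required configuration of lactone 23), i-Pr2NEt (1.5 equiv), 4 Å MS, toluene, 0 °C, 13 (1.3 equiv) added over 4 h
Reagents that add atoms: none
Why: Proposed new method: the carbene is acylated by the 4-nitrophenyl ester to give an α,β-unsaturated acyl azolium whose γ-CH2 (acidified by the azolium and by the acyloxy group) is deprotonated by i-Pr2NEt to an (E)-4-acyloxy azolium dienolate, whose s-cis conformer adds through Cγ to the aldehyde held by the catalyst's carbinol O–H hydrogen bond (bound to the lone pair anti to the alkyl chain, which places that chain endo) in a closed [4+2]-type transition state, so that acyloxy "outside" plus alkyl "endo" gives the 5,6-cis lactone, the catalyst arm blocks one dienolate face (giving 5R in the lactone), the Felkin–Anh preference of the α-methyl aldehyde reinforces 6R, and the alkoxide closes onto the acyl azolium faster than 1,2-acyl migration to release the carbene; the closest known reaction type is carbene-catalysed γ-activation of β-substituted unsaturated aryl esters or enals with formal [4+2] annulation onto activated ketones (trifluoromethyl ketones, isatins), which has not been shown for β-unsubstituted γ-oxy donors or for unactivated aliphatic aldehydes.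

Step 13
Reactants: 23 bis-TBS ether
Product: 24 target, (2R,3R)-2-{(2S,4R)-5-[(2S,3S)-2,3-dimethyloxiran-2-yl]-4-methylpentan-2-yl}-6-oxo-3,6-dihydro-2H-pyran-3-yl (2E,4E,6S)-8-hydroxy-6-(hydroxymethyl)-4-methylocta-2,4-dienoate
Conditions: HF·pyridine, excess pyridine, THF, 0 °C to rt
Reagents that add atoms: none
Why: Fluoride-mediated desilylation with pyridine-buffered HF·pyridine cleaves the two primary silyl ethers under near-neutral conditions that a trisubstituted epoxide, the dienoate and the base-sensitive acyloxy lactone tolerate, and no stereocentre is involved.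

## Compound list
1 | 4-[(tert-butyldimethylsilyl)oxy]butanal | O=CCCCO[Si](C)(C)C(C)(C)C | starting material
2 | formaldehyde | C=O | starting material
3 | (2R)-4-[(tert-butyldimethylsilyl)oxy]-2-(hydroxymethyl)butanal | O=C[C@@H](CO)CCO[Si](C)(C)C(C)(C)C | intermediate
4 | (2R)-4-[(tert-butyldimethylsilyl)oxy]-2-{[(tert-butyldimethylsilyl)oxy]methyl}butanal | O=C[C@@H](CO[Si](C)(C)C(C)(C)C)CCO[Si](C)(C)C(C)(C)C | intermediate
5 | 2-(triphenyl-λ5-phosphanylidene)propanal | CC(C=O)=P(c1ccccc1)(c1ccccc1)c1ccccc1 | starting material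
6 | (2E,4S)-6-[(tert-butyldimethylsilyl)oxy]-4-{[(tert-butyldimethylsilyl)oxy]methyl}-2-methylhex-2-enal | CC(/C=O)=C\[C@@H](CO[Si](C)(C)C(C)(C)C)CCO[Si](C)(C)C(C)(C)C | intermediate
7 | (diethoxyphosphoryl)acetic acid | CCOP(=O)(CC(=O)O)OCC | starting material
8 | dilithium salt (carboxylate, α-carbanion) of (diethoxyphosphoryl)acetic acid | [Li+].[Li+].CCOP(=O)([CH-]C([O-])=O)OCC | intermediate
9 | (2E,4E,6S)-8-[(tert-butyldimethylsilyl)oxy]-6-{[(tert-butyldimethylsilyl)oxy]methyl}-4-methylocta-2,4-dienoic acid | CC(/C=C/C(=O)O)=C\[C@@H](CO[Si](C)(C)C(C)(C)C)CCO[Si](C)(C)C(C)(C)C | intermediate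
10 | (2E)-4-bromobut-2-enoic acid | OC(=O)/C=C/CBr | starting material
11 | 4-nitrophenol | Oc1ccc(cc1)[N+](=O)[O-] | starting material
12 | 4-nitrophenyl (2E)-4-bromobut-2-enoate | O=C(/C=C/CBr)Oc1ccc(cc1)[N+](=O)[O-] | intermediate
13 | 4-nitrophenyl (2E)-4-{[(2E,4E,6S)-8-[(tert-butyldimethylsilyl)oxy]-6-{[(tert-butyldimethylsilyl)oxy]methyl}-4-methylocta-2,4-dienoyl]oxy}but-2-enoate | CC(/C=C/C(=O)OC/C=C/C(=O)Oc1ccc(cc1)[N+](=O)[O-])=C\[C@@H](CO[Si](C)(C)C(C)(C)C)CCO[Si](C)(C)C(C)(C)C | intermediate
14 | meso-2,4-dimethylglutaric anhydride, (3R,5S)-3,5-dimethyloxane-2,6-dione | C[C@@H]1C[C@H](C)C(=O)OC1=O | starting material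
15 | (2R,4S)-5-methoxy-2,4-dimethyl-5-oxopentanoic acid | COC(=O)[C@@H](C)C[C@@H](C)C(=O)O | intermediate
16 | methyl (2S,4R)-5-hydroxy-2,4-dimethylpentanoate | COC(=O)[C@@H](C)C[C@@H](C)CO | intermediate
17 | methyl (2S,4R)-5-iodo-2,4-dimethylpentanoate | COC(=O)[C@@H](C)C[C@@H](C)CI | intermediate
18 | (2E)-2-bromobut-2-ene | C/C=C(\C)Br | starting material
19 | [(2R,4S)-5-methoxy-2,4-dimethyl-5-oxopentyl]zinc iodide | COC(=O)[C@@H](C)C[C@@H](C)C[Zn]I | intermediate
20 | methyl (2S,4R,6E)-2,4,6-trimethyloct-6-enoate | COC(=O)[C@@H](C)C[C@@H](C)C/C(C)=C/C | intermediate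
21 | methyl (2S,4R)-5-[(2S,3S)-2,3-dimethyloxiran-2-yl]-2,4-dimethylpentanoate | COC(=O)[C@@H](C)C[C@@H](C)C[C@]1(C)O[C@H]1C | intermediate
22 | (2S,4R)-5-[(2S,3S)-2,3-dimethyloxiran-2-yl]-2,4-dimethylpentanal | O=C[C@@H](C)C[C@@H](C)C[C@]1(C)O[C@H]1C | intermediate
23 | bis-TBS ether of the target (full name in step 12) | CC(/C=C/C(=O)O[C@@H]1C=CC(=O)O[C@@H]1[C@@H](C)C[C@@H](C)C[C@]1(C)O[C@H]1C)=C\[C@@H](CO[Si](C)(C)C(C)(C)C)CCO[Si](C)(C)C(C)(C)C | intermediate
24 | CNP0160449.1 (full name in step 13) | CC(/C=C/C(=O)O[C@@H]1C=CC(=O)O[C@@H]1[C@@H](C)C[C@@H](C)C[C@]1(C)O[C@H]1C)=C\[C@@H](CO)CCO | target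

## Count and risks
Total step count: 13. Longest linear sequence: 8 (steps 6, 7, 8, 9, 10, 11, 12, 13).

**Most likely to fail, first: step 12 (the proposed annulation).**
- The donor has no β-substituent. Oligomerisation by Michael addition to the acyl azolium, or α- instead of γ-attack, could therefore compete.
- The aldehyde is unactivated.
- The product can ring-open if it is left with base.
- The cis/trans ratio is untested.

The fallback sets out from 22 and comes back at 23, and uses only known chemistry.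
- 22 is added to the (Z)-γ-alkoxyallylborane made from allyl 4-methoxybenzyl ether (s-BuLi, THF, −78 °C; (−)-Ipc2BOMe; BF3·OEt2). Work-up with NaOH/H2O2 gives the syn homoallylic alcohol (3R,4R,5S,7R)-8-[(2S,3S)-2,3-dimethyloxiran-2-yl]-3-[(4-methoxyphenyl)methoxy]-5,7-dimethyloct-1-en-4-ol F1.
- Acryloyl chloride and i-Pr2NEt (CH2Cl2, 0 °C) give (3R,4R,5S,7R)-8-[(2S,3S)-2,3-dimethyloxiran-2-yl]-3-[(4-methoxyphenyl)methoxy]-5,7-dimethyloct-1-en-4-yl prop-2-enoate F2.
- Ring-closing metathesis with the second-generation Grubbs catalyst (CH2Cl2, 40 °C) gives (5R,6R)-6-{(2S,4R)-5-[(2S,3S)-2,3-dimethyloxiran-2-yl]-4-methylpentan-2-yl}-5-[(4-methoxyphenyl)methoxy]-5,6-dihydro-2H-pyran-2-one F3.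
- DDQ (CH2Cl2/pH 7 buffer) gives (5R,6R)-6-{(2S,4R)-5-[(2S,3S)-2,3-dimethyloxiran-2-yl]-4-methylpentan-2-yl}-5-hydroxy-5,6-dihydro-2H-pyran-2-one F4.
- Yamaguchi esterification of F4 with acid 9 (2,4,6-trichlorobenzoyl chloride, Et3N, DMAP, toluene) gives 23.

**Second: step 13.** HF could open the trisubstituted epoxide to a fluorohydrin before both silyl ethers are gone. The fallback moves the epoxidation to the end. It sets out from 20 and comes back at 24.
- i-Bu2AlH (CH2Cl2, −78 °C) converts 20 into (2S,4R,6E)-2,4,6-trimethyloct-6-enal F5.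
- The lactone is built from F5 and 13 as in step 12 (or from F5 and 9 by the allylboration, metathesis and esterification sequence above). This gives (2R,3R)-2-[(2S,4R,6E)-4,6-dimethyloct-6-en-2-yl]-6-oxo-3,6-dihydro-2H-pyran-3-yl (2E,4E,6S)-8-[(tert-butyldimethylsilyl)oxy]-6-{[(tert-butyldimethylsilyl)oxy]methyl}-4-methylocta-2,4-dienoate F6.
- HF·pyridine gives the diol (2R,3R)-2-[(2S,4R,6E)-4,6-dimethyloct-6-en-2-yl]-6-oxo-3,6-dihydro-2H-pyran-3-yl (2E,4E,6S)-8-hydroxy-6-(hydroxymethyl)-4-methylocta-2,4-dienoate F7.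
- The only electron-rich alkene of F7 is epoxidised with stoichiometric ent-Shi ketone, Oxone (2KHSO5·KHSO4·K2SO4) and NaHCO3 at about pH 8 (MeCN/aq Na2EDTA, 0 °C) to give 24.

**Third: step 5.** The aryl ester of 12 may be hydrolysed or scrambled while the carboxylate is alkylated. The fallback replaces the substitution by olefin metathesis. It sets out from 9 and comes back at 13.
- Allyl bromide and K2CO3 (DMF) give prop-2-en-1-yl (2E,4E,6S)-8-[(tert-butyldimethylsilyl)oxy]-6-{[(tert-butyldimethylsilyl)oxy]methyl}-4-methylocta-2,4-dienoate F8.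
- E-selective cross-metathesis of the terminal alkene of F8 with commercial 4-nitrophenyl acrylate (second-generation Hoveyda–Grubbs catalyst, CH2Cl2, 40 °C) gives 13. The conjugated, more substituted dienoate alkenes stay out of the reaction.

## Further compounds
F1 | step 12 | (3R,4R,5S,7R)-8-[(2S,3S)-2,3-dimethyloxiran-2-yl]-3-[(4-methoxyphenyl)methoxy]-5,7-dimethyloct-1-en-4-ol | C=C[C@@H](OCc1ccc(OC)cc1)[C@H](O)[C@@H](C)C[C@@H](C)C[C@]1(C)O[C@H]1C
F2 | step 12 | (3R,4R,5S,7R)-8-[(2S,3S)-2,3-dimethyloxiran-2-yl]-3-[(4-methoxyphenyl)methoxy]-5,7-dimethyloct-1-en-4-yl prop-2-enoate | C=C[C@@H](OCc1ccc(OC)cc1)[C@H](OC(=O)C=C)[C@@H](C)C[C@@H](C)C[C@]1(C)O[C@H]1C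
F3 | step 12 | (5R,6R)-6-{(2S,4R)-5-[(2S,3S)-2,3-dimethyloxiran-2-yl]-4-methylpentan-2-yl}-5-[(4-methoxyphenyl)methoxy]-5,6-dihydro-2H-pyran-2-one | COc1ccc(CO[C@@H]2C=CC(=O)O[C@@H]2[C@@H](C)C[C@@H](C)C[C@]3(C)O[C@H]3C)cc1
F4 | step 12 | (5R,6R)-6-{(2S,4R)-5-[(2S,3S)-2,3-dimethyloxiran-2-yl]-4-methylpentan-2-yl}-5-hydroxy-5,6-dihydro-2H-pyran-2-one | O[C@@H]1C=CC(=O)O[C@@H]1[C@@H](C)C[C@@H](C)C[C@]2(C)O[C@H]2C
F5 | step 13 | (2S,4R,6E)-2,4,6-trimethyloct-6-enal | O=C[C@@H](C)C[C@@H](C)C/C(C)=C/C
F6 | step 13 | (2R,3R)-2-[(2S,4R,6E)-4,6-dimethyloct-6-en-2-yl]-6-oxo-3,6-dihydro-2H-pyran-3-yl (2E,4E,6S)-8-[(tert-butyldimethylsilyl)oxy]-6-{[(tert-butyldimethylsilyl)oxy]methyl}-4-methylocta-2,4-dienoate | CC(/C=C/C(=O)O[C@@H]1C=CC(=O)O[C@@H]1[C@@H](C)C[C@@H](C)C/C(C)=C/C)=C\[C@@H](CO[Si](C)(C)C(C)(C)C)CCO[Si](C)(C)C(C)(C)C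
F7 | step 13 | (2R,3R)-2-[(2S,4R,6E)-4,6-dimethyloct-6-en-2-yl]-6-oxo-3,6-dihydro-2H-pyran-3-yl (2E,4E,6S)-8-hydroxy-6-(hydroxymethyl)-4-methylocta-2,4-dienoate | CC(/C=C/C(=O)O[C@@H]1C=CC(=O)O[C@@H]1[C@@H](C)C[C@@H](C)C/C(C)=C/C)=C\[C@@H](CO)CCO
F8 | step 5 | prop-2-en-1-yl (2E,4E,6S)-8-[(tert-butyldimethylsilyl)oxy]-6-{[(tert-butyldimethylsilyl)oxy]methyl}-4-methylocta-2,4-dienoate | CC(/C=C/C(=O)OCC=C)=C\[C@@H](CO[Si](C)(C)C(C)(C)C)CCO[Si](C)(C)C(C)(C)C
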